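## Retrosynthetic overview

1. Target ⇐ a ten-membered C8 alcohol whose lactone carbonyl (C12) is masked as a lactol methyl acetal and whose C14/C15 hydroxyls are silyl ethers (end game: acylation, acetal hydrolysis, lactol oxidation, desilylation).
2. Ten-membered ring ⇐ acyclic bromo-tetraene by cutting C9–C10. C8(O)–C9H2–C10(=C1) is a homoallylic alcohol inside the carbocycle, the retron of alkene 1,2-diboration / primary-selective cross-coupling / oxidation; a vinyl group on C7 and a (Z)-alkenyl bromide at C10 therefore supply the C8–O bond, the C8 configuration, the C9–C10 bond and the ring.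
3. The two trisubstituted alkenes ⇐ two Wittig reactions with α-substituted stabilised ylides (ester trans to the chain, which is the ring-cis geometry needed); the esters become the C14 and C15 alcohols.
4. C6/C7 ⇐ (S)-5-(hydroxymethyl)furan-2(5H)-one: its stereocentre becomes C6 and directs the trans addition of the vinyl group to C7; C8 is then set by the catalyst.
5. Ring order: five-membered O-heterocycle first (bought, carried as acetal, reoxidised to the α-methylene lactone at the end), ten-membered carbocycle second (key step).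

Key step: step 13

Remark on numbering: C1–C15 are the carbons of the germacrane skeleton of the target (C6 = O–CH of the lactone, C7 = ring-fusion CH, C8 = acyloxy CH, C9 = the ring CH2 next to it, C10 and C4 = the alkene carbons bearing the CH2OH carbons C14 and C15, C11–C13 = the α-methylene lactone carbons).

Assumption: the lactol/acetal carbon C12 is carried from step 4 to step 15 as a mixture of both configurations, which converge in step 16; this centre is left unassigned in the SMILES.

Assumption: L* in step 13 is the antipode of the TADDOL-derived phenylphosphonite ligand that directs boron to the face of the vinyl group giving the (8R) carbinol; catalyst control is taken to outweigh the neighbouring C7 centre.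

## Route

Step 1
Reactants: 1 (S)-5-(hydroxymethyl)furan-2(5H)-one
Product: 2 (S)-5-{[tert-butyl(diphenyl)silyl]oxymethyl}furan-2(5H)-one
Conditions: TBDPSCl, imidazole, CH2Cl2, 0 °C to rt
Reagents that add atoms: tert-butyl(chloro)diphenylsilane CC(C)(C)[Si](Cl)(c1ccccc1)c1ccccc1
Why: Silyl ether formation on the primary alcohol with imidazole as base installs a bulky group that will shield one face of the butenolide, and the stereocentre (future C6) is untouched.

Step 2
Reactants: 2 silyl-protected butenolide; 3 vinylmagnesium bromide (CH2=CHMgBr)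
Product: 5 (3R,4S,5S)-5-{[tert-butyl(diphenyl)silyl]oxymethyl}-3-[(dimethylamino)methyl]-4-vinyldihydrofuran-2(3H)-one, via bromomagnesium lactone enolate 4 (not isolated)
Conditions: CH2=CHMgBr, CuBr·SMe2 (cat.), THF, −78 °C; then [CH2=NMe2]I, −78 °C to rt
Reagents that add atoms: dimethyl(methylidene)ammonium iodide C[N+](C)=C.[I-]
Why: Copper-catalysed conjugate addition of the vinyl Grignard reagent occurs anti to the silyloxymethyl group and so sets C7 trans to C6, and the magnesium enolate is then aminomethylated anti to the new vinyl group (tandem conjugate addition–Mannich reaction), giving a C11 centre that is removed in step 3.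

Step 3
Reactants: 5 Mannich base
Product: 7 (4S,5S)-5-{[tert-butyl(diphenyl)silyl]oxymethyl}-3-methylidene-4-vinyldihydrofuran-2(3H)-one, via trimethylammonium iodide 6 (not isolated)
Conditions: MeI, THF/MeOH, rt; then NaHCO3 (aq), CH2Cl2, rt
Reagents that add atoms: iodomethane CI (its methyl group is in 6 only)
Why: Exhaustive N-methylation followed by bicarbonate-induced loss of trimethylamine (Hofmann-type β-elimination of a Mannich base) unveils the α-methylene lactone under conditions too mild to epimerise C7 or to move the double bond into the ring.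

Step 4
Reactants: 7 α-methylene lactone
Product: 9 tert-butyl{[(2S,3S)-5-methoxy-4-methylidene-3-vinyltetrahydrofuran-2-yl]methoxy}diphenylsilane (both C5 epimers), via lactol 8 (not isolated)
Conditions: i-Bu2AlH, CH2Cl2, −78 °C; aqueous KNaC4H4O6 work-up; then MeOH, PPTS (cat.), rt
Reagents that add atoms: methanol CO
Why: i-Bu2AlH adds once to the lactone carbonyl at −78 °C (1,2-reduction through a stable tetrahedral aluminate) and the crude allylic lactol is converted by acid-catalysed acetalisation into the methyl acetal, which masks C12 against base, hydride and conjugate addition.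

Step 5
Reactants: 9 silyl acetal
Product: 10 [(2S,3S)-5-methoxy-4-methylidene-3-vinyltetrahydrofuran-2-yl]methanol (both C5 epimers)
Conditions: Bu4NF, THF, 0 °C to rt
Reagents that add atoms: none
Why: Fluoride cleaves the Si–O bond (desilylation) without touching the acetal or the alkenes.

Step 6
Reactants: 11 ethyl (triphenyl-λ5-phosphanylidene)acetate; 12 tert-butyl(3-iodopropoxy)dimethylsilane
Product: 13 ethyl 5-{[tert-butyl(dimethyl)silyl]oxy}-2-(triphenyl-λ5-phosphanylidene)pentanoate
Conditions: MeCN, reflux (two equivalents of 11)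
Reagents that add atoms: none
Why: C-Alkylation of the stabilised ylide by the primary iodide gives a phosphonium salt that the second equivalent of ylide deprotonates (alkylation–transylidation), delivering the α-substituted stabilised ylide that carries C1–C4 and C15.

Step 7
Reactants: 10 acetal alcohol; 13 α-substituted ylide
Product: 15 ethyl (2E)-5-{[tert-butyl(dimethyl)silyl]oxy}-2-{[(2R,3S)-5-methoxy-4-methylidene-3-vinyltetrahydrofuran-2-yl]methylidene}pentanoate, via oxolane-2-carbaldehyde 14 (not isolated)
Conditions: Dess–Martin periodinane, pyridine, CH2Cl2, 0 °C to rt; then 13, CH2Cl2, rt to 40 °C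
Reagents that add atoms: none
Why: Dess–Martin oxidation gives the α-alkoxy aldehyde, which is olefinated at once with the α-branched stabilised ylide (Wittig reaction); such ylides place the ester trans to the aldehyde-derived substituent, which is the C4=C5 geometry of the target (C3 cis to C6), and the neutral conditions do not epimerise C6.

Step 8
Reactants: 15 silyloxy enoate
Product: 16 ethyl (2E)-5-hydroxy-2-{[(2R,3S)-5-methoxy-4-methylidene-3-vinyltetrahydrofuran-2-yl]methylidene}pentanoate
Conditions: PPTS (cat.), MeOH, rt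
Reagents that add atoms: none
Why: Acid-catalysed methanolysis removes the primary tert-butyldimethylsilyl ether (desilylation), and exchange at the methyl acetal is degenerate in methanol.

Step 9
Reactants: 11 ethyl (triphenyl-λ5-phosphanylidene)acetate
Product: 18 ethyl bromo(triphenyl-λ5-phosphanylidene)acetate, via bromophosphonium bromide 17 (not isolated)
Conditions: Br2, CH2Cl2, 0 °C; then NaOH (aq), 0 °C
Reagents that add atoms: bromine BrBr
Why: Electrophilic bromination of the stabilised ylide at carbon gives the bromophosphonium salt, which aqueous NaOH deprotonates to the isolable α-bromo ylide (ylide halogenation).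

Step 10
Reactants: 16 hydroxy enoate; 18 α-bromo ylide
Product: 20 diethyl (2Z,6E)-2-bromo-6-{[(2R,3S)-5-methoxy-4-methylidene-3-vinyltetrahydrofuran-2-yl]methylidene}hept-2-enedioate, via 5-oxopentanoate 19 (not isolated)
Conditions: Dess–Martin periodinane, pyridine, CH2Cl2, 0 °C to rt; then 18, CH2Cl2, rt
Reagents that add atoms: none
Why: Dess–Martin oxidation followed by Wittig reaction with the α-bromo stabilised ylide should give the (Z)-α-bromo enoate (ester trans to the chain, bromine cis to C2), which fixes the C1=C10 geometry that the key step retains.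

Step 11
Reactants: 20 bromo diester
Product: 21 (2Z,6E)-2-bromo-6-{[(2R,3S)-5-methoxy-4-methylidene-3-vinyltetrahydrofuran-2-yl]methylidene}hept-2-ene-1,7-diol
Conditions: i-Bu2AlH (excess), CH2Cl2, −78 °C; aqueous KNaC4H4O6 work-up
Reagents that add atoms: none
Why: i-Bu2AlH reduces both conjugated esters to the allylic alcohols (1,2-reduction) and leaves the alkenyl bromide, the acetal and both alkene geometries unchanged.

Step 12
Reactants: 21 bromo diol
Product: 22 (2Z,6E)-2-bromo-1,7-bis{[tert-butyl(diphenyl)silyl]oxy}-6-{[(2R,3S)-5-methoxy-4-methylidene-3-vinyltetrahydrofuran-2-yl]methylidene}hept-2-ene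
Conditions: TBDPSCl, imidazole, DMF, rt
Reagents that add atoms: tert-butyl(chloro)diphenylsilane CC(C)(C)[Si](Cl)(c1ccccc1)c1ccccc1
Why: Silyl ether formation on both primary allylic alcohols gives ethers that survive the aqueous KOH and peroxide of step 13.

Step 13
Reactants: 22 acyclic bromo-tetraene
Product: 25 (3aR,4R,6E,10E,11aR)-6,10-bis({[tert-butyl(diphenyl)silyl]oxy}methyl)-2-methoxy-3-methylidene-2,3,3a,4,5,8,9,11a-octahydrocyclodeca[b]furan-4-ol (both C2 epimers), via acyclic bis(boronate) 23 (not isolated), via macrocyclic boronate 24 (not isolated)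
Conditions: Pt(dba)3 (cat.), L* (chiral TADDOL phenylphosphonite), B2pin2, THF, 60 °C; then Pd(OAc)2 (cat.), RuPhos, KOH, THF/H2O, 70 °C, high dilution; then H2O2 (aq), NaOH, 0 °C to rt
Reagents that add atoms: bis(pinacolato)diboron CC1(C)OB(OC1(C)C)B1OC(C)(C)C(C)(C)O1 (boron groups of 23 and 24); hydrogen peroxide OO (the C8 oxygen of 25)
Why: Proposed new method: this is an intramolecular, ring-closing version of the known one-pot sequence in which zerovalent platinum with a chiral phosphonite adds B2pin2 syn across a monosubstituted alkene, the primary C–B bond of the resulting 1,2-bis(boronate), activated by its secondary neighbour, transmetalates selectively to an alkenylpalladium bromide (divalent palladium, formed by oxidative addition of the C10–Br bond to zerovalent palladium), and the surviving secondary boronate is oxidised to the carbinol with retention; the closest known reaction types are that intermolecular diboration/cross-coupling/oxidation cascade and medium-ring B-alkyl Suzuki–Miyaura macrocyclisations onto alkenyl halides. The ten-membered carbocycle is closed at C9–C10 by C(sp3)–C(sp2) reductive elimination from an eleven-membered alkyl(alkenyl)palladium ring, endo with respect to the C1=C10 double bond, whose geometry (bromine cis to C2) is retained and becomes the ring-cis alkene. C8 is the only new stereocentre: it is set by the platinum–ligand complex in the diboration and carried unchanged through the coupling and the stereoretentive C–B to C–O oxidation. The step needs chemoselectivity for the one monosubstituted alkene (all others are 1,1-di- or trisubstituted and, C12 being an acetal, unconjugated), site selectivity for the primary C9 boronate over the secondary C8 boronate (also ten- against nine-membered ring) and stability to aqueous KOH, which the acetal and the silyl ethers provide; no free hydroxyl group is present that could redirect the coupling to C8.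

Step 14
Reactants: 25 macrocyclic alcohol; 26 3-methylbutanoic anhydride
Product: 27 (3aR,4R,6E,10E,11aR)-6,10-bis({[tert-butyl(diphenyl)silyl]oxy}methyl)-2-methoxy-3-methylidene-2,3,3a,4,5,8,9,11a-octahydrocyclodeca[b]furan-4-yl 3-methylbutanoate (both C2 epimers)
Conditions: 26, DMAP (cat.), Et3N, CH2Cl2, rt
Reagents that add atoms: none
Why: DMAP-catalysed acylation of the only free hydroxyl group with the anhydride (nucleophilic-catalysis esterification) installs the isovalerate at C8 with retention of configuration.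

Step 15
Reactants: 27 acetal ester
Product: 28 (3aR,4R,6E,10E,11aR)-6,10-bis({[tert-butyl(diphenyl)silyl]oxy}methyl)-2-hydroxy-3-methylidene-2,3,3a,4,5,8,9,11a-octahydrocyclodeca[b]furan-4-yl 3-methylbutanoate (both C2 epimers)
Conditions: AcOH/THF/H2O, rt
Reagents that add atoms: water O
Why: Mild aqueous acid hydrolyses the allylic methyl acetal through its stabilised oxocarbenium ion (acetal hydrolysis) while the silyl ethers, the ester and the ring alkenes are left intact.

Step 16
Reactants: 28 lactol
Product: 29 (3aR,4R,6E,10E,11aR)-6,10-bis({[tert-butyl(diphenyl)silyl]oxy}methyl)-3-methylidene-2-oxo-2,3,3a,4,5,8,9,11a-octahydrocyclodeca[b]furan-4-yl 3-methylbutanoate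
Conditions: Dess–Martin periodinane, pyridine, CH2Cl2, 0 °C to rt
Reagents that add atoms: none
Why: Dess–Martin periodinane oxidises the lactol, the only hydroxyl group present, to the α-methylene-γ-butyrolactone (lactol oxidation), which also removes the C12 stereocentre.

Step 17
Reactants: 29 bis-silyl lactone
Product: 30 (3aR,4R,6E,10E,11aR)-6,10-bis(hydroxymethyl)-3-methylidene-2-oxo-2,3,3a,4,5,8,9,11a-octahydrocyclodeca[b]furan-4-yl 3-methylbutanoate (CNP0199826.1)
Conditions: HF·pyridine, pyridine, THF, 0 °C to rt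
Reagents that add atoms: none
Why: Buffered HF·pyridine cleaves both primary tert-butyldiphenylsilyl ethers (desilylation) under non-basic conditions that spare the α-methylene lactone and the isovalerate and should give the target.

## Compound list

1 | (S)-5-(hydroxymethyl)furan-2(5H)-one | O=C1O[C@H](CO)C=C1 | starting material
2 | (S)-5-{[tert-butyl(diphenyl)silyl]oxymethyl}furan-2(5H)-one | O=C1O[C@H](CO[Si](c2ccccc2)(c2ccccc2)C(C)(C)C)C=C1 | intermediate
3 | vinylmagnesium bromide | C=C[Mg]Br | starting material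
4 | bromomagnesium enolate of the 4,5-trans 4-vinyl lactone (vinyl anti to the silyloxymethyl group) | Br[Mg]OC1O[C@H](CO[Si](c2ccccc2)(c2ccccc2)C(C)(C)C)[C@@H](C=C)C=1 | intermediate
5 | (3R,4S,5S)-5-{[tert-butyl(diphenyl)silyl]oxymethyl}-3-[(dimethylamino)methyl]-4-vinyldihydrofuran-2(3H)-one | O=C1O[C@H](CO[Si](c2ccccc2)(c2ccccc2)C(C)(C)C)[C@@H](C=C)[C@@H]1CN(C)C | intermediate
6 | {[(3R,4S,5S)-5-{[tert-butyl(diphenyl)silyl]oxymethyl}-2-oxo-4-vinyltetrahydrofuran-3-yl]methyl}trimethylammonium iodide | O=C1O[C@H](CO[Si](c2ccccc2)(c2ccccc2)C(C)(C)C)[C@@H](C=C)[C@@H]1C[N+](C)(C)C.[I-] | intermediate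
7 | (4S,5S)-5-{[tert-butyl(diphenyl)silyl]oxymethyl}-3-methylidene-4-vinyldihydrofuran-2(3H)-one | O=C1O[C@H](CO[Si](c2ccccc2)(c2ccccc2)C(C)(C)C)[C@@H](C=C)C1=C | intermediate
8 | (4S,5S)-5-{[tert-butyl(diphenyl)silyl]oxymethyl}-3-methylidene-4-vinyltetrahydrofuran-2-ol (both C2 epimers) | OC1O[C@H](CO[Si](c2ccccc2)(c2ccccc2)C(C)(C)C)[C@@H](C=C)C1=C | intermediate
9 | tert-butyl{[(2S,3S)-5-methoxy-4-methylidene-3-vinyltetrahydrofuran-2-yl]methoxy}diphenylsilane (both C5 epimers) | COC1O[C@H](CO[Si](c2ccccc2)(c2ccccc2)C(C)(C)C)[C@@H](C=C)C1=C | intermediate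
10 | [(2S,3S)-5-methoxy-4-methylidene-3-vinyltetrahydrofuran-2-yl]methanol (both C5 epimers) | COC1O[C@H](CO)[C@@H](C=C)C1=C | intermediate
11 | ethyl (triphenyl-λ5-phosphanylidene)acetate | CCOC(=O)C=P(c1ccccc1)(c1ccccc1)c1ccccc1 | starting material
12 | tert-butyl(3-iodopropoxy)dimethylsilane | CC(C)(C)[Si](C)(C)OCCCI | starting material
13 | ethyl 5-{[tert-butyl(dimethyl)silyl]oxy}-2-(triphenyl-λ5-phosphanylidene)pentanoate | CCOC(=O)C(CCCO[Si](C)(C)C(C)(C)C)=P(c1ccccc1)(c1ccccc1)c1ccccc1 | intermediate
14 | (2S,3S)-5-methoxy-4-methylidene-3-vinyltetrahydrofuran-2-carbaldehyde (both C5 epimers) | COC1O[C@H](C=O)[C@@H](C=C)C1=C | intermediate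
15 | ethyl (2E)-5-{[tert-butyl(dimethyl)silyl]oxy}-2-{[(2R,3S)-5-methoxy-4-methylidene-3-vinyltetrahydrofuran-2-yl]methylidene}pentanoate | COC1O[C@H](/C=C(/C(=O)OCC)CCCO[Si](C)(C)C(C)(C)C)[C@@H](C=C)C1=C | intermediate
16 | ethyl (2E)-5-hydroxy-2-{[(2R,3S)-5-methoxy-4-methylidene-3-vinyltetrahydrofuran-2-yl]methylidene}pentanoate | COC1O[C@H](/C=C(/C(=O)OCC)CCCO)[C@@H](C=C)C1=C | intermediate
17 | (1-bromo-2-ethoxy-2-oxoethyl)triphenylphosphonium bromide | CCOC(=O)C(Br)[P+](c1ccccc1)(c1ccccc1)c1ccccc1.[Br-] | intermediate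
18 | ethyl bromo(triphenyl-λ5-phosphanylidene)acetate | CCOC(=O)C(Br)=P(c1ccccc1)(c1ccccc1)c1ccccc1 | intermediate
19 | ethyl (2E)-2-{[(2R,3S)-5-methoxy-4-methylidene-3-vinyltetrahydrofuran-2-yl]methylidene}-5-oxopentanoate | COC1O[C@H](/C=C(/C(=O)OCC)CCC=O)[C@@H](C=C)C1=C | intermediate
20 | diethyl (2Z,6E)-2-bromo-6-{[(2R,3S)-5-methoxy-4-methylidene-3-vinyltetrahydrofuran-2-yl]methylidene}hept-2-enedioate | COC1O[C@H](/C=C(/C(=O)OCC)CC/C=C(/C(=O)OCC)Br)[C@@H](C=C)C1=C | intermediate
21 | (2Z,6E)-2-bromo-6-{[(2R,3S)-5-methoxy-4-methylidene-3-vinyltetrahydrofuran-2-yl]methylidene}hept-2-ene-1,7-diol | COC1O[C@H](/C=C(/CO)CC/C=C(/CO)Br)[C@@H](C=C)C1=C | intermediate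
22 | (2Z,6E)-2-bromo-1,7-bis{[tert-butyl(diphenyl)silyl]oxy}-6-{[(2R,3S)-5-methoxy-4-methylidene-3-vinyltetrahydrofuran-2-yl]methylidene}hept-2-ene | COC1O[C@H](/C=C(/CO[Si](c2ccccc2)(c2ccccc2)C(C)(C)C)CC/C=C(/CO[Si](c2ccccc2)(c2ccccc2)C(C)(C)C)Br)[C@@H](C=C)C1=C | intermediate
23 | compound 22 with the vinyl group replaced by a (1R)-1,2-bis(4,4,5,5-tetramethyl-1,3,2-dioxaborolan-2-yl)ethyl group | COC1O[C@H](/C=C(/CO[Si](c2ccccc2)(c2ccccc2)C(C)(C)C)CC/C=C(/CO[Si](c2ccccc2)(c2ccccc2)C(C)(C)C)Br)[C@@H]([C@@H](CB2OC(C)(C)C(C)(C)O2)B2OC(C)(C)C(C)(C)O2)C1=C | intermediate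
24 | 2-[(3aS,4R,6E,10E,11aR)-6,10-bis({[tert-butyl(diphenyl)silyl]oxy}methyl)-2-methoxy-3-methylidene-2,3,3a,4,5,8,9,11a-octahydrocyclodeca[b]furan-4-yl]-4,4,5,5-tetramethyl-1,3,2-dioxaborolane | C=C1C(OC)O[C@@H]2/C=C(/CO[Si](c3ccccc3)(c3ccccc3)C(C)(C)C)CC/C=C(/CO[Si](c3ccccc3)(c3ccccc3)C(C)(C)C)C[C@@H](B3OC(C)(C)C(C)(C)O3)[C@@H]12 | intermediate
25 | (3aR,4R,6E,10E,11aR)-6,10-bis({[tert-butyl(diphenyl)silyl]oxy}methyl)-2-methoxy-3-methylidene-2,3,3a,4,5,8,9,11a-octahydrocyclodeca[b]furan-4-ol | C=C1C(OC)O[C@@H]2/C=C(/CO[Si](c3ccccc3)(c3ccccc3)C(C)(C)C)CC/C=C(/CO[Si](c3ccccc3)(c3ccccc3)C(C)(C)C)C[C@@H](O)[C@@H]12 | intermediate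
26 | 3-methylbutanoic anhydride | CC(C)CC(=O)OC(=O)CC(C)C | starting material
27 | (3aR,4R,6E,10E,11aR)-6,10-bis({[tert-butyl(diphenyl)silyl]oxy}methyl)-2-methoxy-3-methylidene-2,3,3a,4,5,8,9,11a-octahydrocyclodeca[b]furan-4-yl 3-methylbutanoate | C=C1C(OC)O[C@@H]2/C=C(/CO[Si](c3ccccc3)(c3ccccc3)C(C)(C)C)CC/C=C(/CO[Si](c3ccccc3)(c3ccccc3)C(C)(C)C)C[C@@H](OC(=O)CC(C)C)[C@@H]12 | intermediate
28 | (3aR,4R,6E,10E,11aR)-6,10-bis({[tert-butyl(diphenyl)silyl]oxy}methyl)-2-hydroxy-3-methylidene-2,3,3a,4,5,8,9,11a-octahydrocyclodeca[b]furan-4-yl 3-methylbutanoate | C=C1C(O)O[C@@H]2/C=C(/CO[Si](c3ccccc3)(c3ccccc3)C(C)(C)C)CC/C=C(/CO[Si](c3ccccc3)(c3ccccc3)C(C)(C)C)C[C@@H](OC(=O)CC(C)C)[C@@H]12 | intermediate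
29 | (3aR,4R,6E,10E,11aR)-6,10-bis({[tert-butyl(diphenyl)silyl]oxy}methyl)-3-methylidene-2-oxo-2,3,3a,4,5,8,9,11a-octahydrocyclodeca[b]furan-4-yl 3-methylbutanoate | C=C1C(=O)O[C@@H]2/C=C(/CO[Si](c3ccccc3)(c3ccccc3)C(C)(C)C)CC/C=C(/CO[Si](c3ccccc3)(c3ccccc3)C(C)(C)C)C[C@@H](OC(=O)CC(C)C)[C@@H]12 | intermediate
30 | (3aR,4R,6E,10E,11aR)-6,10-bis(hydroxymethyl)-3-methylidene-2-oxo-2,3,3a,4,5,8,9,11a-octahydrocyclodeca[b]furan-4-yl 3-methylbutanoate (CNP0199826.1) | C=C1C(=O)O[C@@H]2/C=C(/CO)CC/C=C(/CO)C[C@@H](OC(=O)CC(C)C)[C@@H]12 | target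

## Step count and risks

Total step count: 17.
Longest linear sequence: 15 steps (steps 1–5, 7, 8 and 10–17; steps 6 and 9 are side branches).

Steps most likely to fail:

**Step 13.** Intermolecular coupling and oligomerisation, or protodeboronation of the primary boronate, may outrun closure of the ten-membered ring. Zerovalent platinum may also insert into the C–Br bond during the diboration, and the facial selectivity at C8 may be poor if ligand and C7 are mismatched. The fallback sets out from 22 and comes back at 25, closing the ring by a B-alkyl Suzuki–Miyaura macrocyclisation of a β-silyloxyalkylborane, all known reaction types. Tsuji–Wacker oxidation of the vinyl group (PdCl2 (cat.), CuCl, O2, DMF/H2O) would give the methyl ketone F1. Kinetic enolisation on the methyl side and silylation (KN(SiMe3)2, Et3SiCl, THF, −78 °C) would give the triethylsilyl enol ether F2. Hydroboration with 9-BBN would give the B-alkyl-9-borabicyclononane F3, which would not be isolated but coupled in the same flask with the alkenyl bromide (PdCl2(dppf), AsPh3, Cs2CO3, DMF/THF/H2O, high dilution) to the macrocyclic triethylsilyl ether F4. Selective removal of the triethylsilyl group (HF·pyridine, pyridine, THF, 0 °C) would return 25. In this alternative C8 would rest on substrate control in the hydroboration.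

**Step 6.** C-Alkylation of the stabilised ylide by an unactivated primary iodide may be too slow, so that O-alkylation or loss of HI from the iodide takes over. The fallback sets out from 12 and comes back at 15 through a Horner–Wadsworth–Emmons reaction. Alkylation of the sodium salt of triethyl phosphonoacetate with 12 (NaH, DMF, 60 °C) would give the phosphonate F5. Reaction of F5 with aldehyde 14 (generated as in step 7) under LiCl, DBU, MeCN would give 15, the (2E) isomer being separated if necessary.

**Step 2.** The magnesium enolate may be protonated or aminomethylated twice, and 1,2-addition of the Grignard reagent to the lactone carbonyl may compete with conjugate addition. The fallback sets out from 2 and comes back at 7 by separating the two events and methylenating through a carboxylic acid. (CH2=CH)2CuLi with Me3SiCl (THF, −78 °C) and aqueous work-up would give the trans-vinyl lactone F6. LiN(i-Pr)2 (THF, −78 °C) then CO2 would give the α-carboxy lactone F7. Aqueous CH2O, Et2NH, NaOAc and AcOH with gentle warming would effect decarboxylative methylenation to 7.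

## Further compounds

F1 | step 13 | methyl ketone: compound 22 with the vinyl group converted into an acetyl group | COC1O[C@H](/C=C(/CO[Si](c2ccccc2)(c2ccccc2)C(C)(C)C)CC/C=C(/CO[Si](c2ccccc2)(c2ccccc2)C(C)(C)C)Br)[C@@H](C(C)=O)C1=C
F2 | step 13 | triethylsilyl enol ether: compound 22 with the vinyl group replaced by 1-(triethylsilyloxy)vinyl | COC1O[C@H](/C=C(/CO[Si](c2ccccc2)(c2ccccc2)C(C)(C)C)CC/C=C(/CO[Si](c2ccccc2)(c2ccccc2)C(C)(C)C)Br)[C@@H](C(=C)O[Si](CC)(CC)CC)C1=C
F3 | step 13 | B-alkyl-9-borabicyclo[3.3.1]nonane: compound 22 with the vinyl group replaced by (1R)-2-(9-borabicyclo[3.3.1]nonan-9-yl)-1-(triethylsilyloxy)ethyl | COC1O[C@H](/C=C(/CO[Si](c2ccccc2)(c2ccccc2)C(C)(C)C)CC/C=C(/CO[Si](c2ccccc2)(c2ccccc2)C(C)(C)C)Br)[C@@H]([C@@H](CB2C3CCCC2CCC3)O[Si](CC)(CC)CC)C1=C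
F4 | step 13 | macrocyclic triethylsilyl ether of 25 | C=C1C(OC)O[C@@H]2/C=C(/CO[Si](c3ccccc3)(c3ccccc3)C(C)(C)C)CC/C=C(/CO[Si](c3ccccc3)(c3ccccc3)C(C)(C)C)C[C@@H](O[Si](CC)(CC)CC)[C@@H]12
F5 | step 6 | ethyl 5-{[tert-butyl(dimethyl)silyl]oxy}-2-(diethoxyphosphoryl)pentanoate | CCOC(=O)C(CCCO[Si](C)(C)C(C)(C)C)P(=O)(OCC)OCC
F6 | step 2 | (4R,5S)-5-{[tert-butyl(diphenyl)silyl]oxymethyl}-4-vinyldihydrofuran-2(3H)-one | O=C1O[C@H](CO[Si](c2ccccc2)(c2ccccc2)C(C)(C)C)[C@@H](C=C)C1
F7 | step 2 | all-trans 5-{[tert-butyl(diphenyl)silyl]oxymethyl}-2-oxo-4-vinyltetrahydrofuran-3-carboxylic acid | O=C1O[C@H](CO[Si](c2ccccc2)(c2ccccc2)C(C)(C)C)[C@@H](C=C)[C@@H]1C(=O)O
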